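The flavone is cut at its C4 carbonyl. This single carbon sits between C4a of ring A and C3 of ring C, so it is supplied by carbon monoxide. A palladium-catalysed carbonylative Sonogashira coupling joins MOM-protected iodophloroglucinol, CO and a 4-benzyloxy-3-(methoxymethoxy)phenylacetylene. It forms C4a–C4 and C4–C3 at once and delivers the whole C6–C3–C6 skeleton as an ynone. Because the three oxygens of ring A are equivalent, ring C can close in only one sense. One acid/base operation then frees 5-, 7- and 3'-OH while 4'-O stays benzylated. The chelated 5-OH resists sulfation, so 7-OH and 3'-OH are sulfated selectively before hydrogenolysis.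

Key step: step 5

Assumption: the target is drawn as the free bis(hydrogen sulfate); the two sulfated compounds would be handled as their disodium salts and are written in the neutral acid form. No numbered compound has a stereocentre or a stereogenic double bond.

Step 1
Reactants: 1 phloroglucinol (anhydrous)
Product: 2 1,3,5-tris(methoxymethoxy)benzene
Conditions: NaH, MOMCl, DMF, 0 °C to rt
Reagents that add atoms: chloromethyl methyl ether (MOMCl), COCCl
Why: Williamson-type O-alkylation (MOM protection) of the three phenoxides; the hard α-chloro ether in a polar aprotic solvent should favour O- over C-alkylation.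

Step 2
Reactants: 2 1,3,5-tris(methoxymethoxy)benzene
Product: 4 2-iodo-1,3,5-tris(methoxymethoxy)benzene, via aryllithium 3 (not isolated)
Conditions: n-BuLi, THF, 0 °C; then I2, −78 °C to rt; aq. Na2S2O3 work-up
Reagents that add atoms: iodine, II
Why: Directed ortho-metalation at a C–H flanked by two chelating OMOM groups (all three ring positions are equivalent, so only one aryllithium can form), followed by iodinolysis of the C–Li bond.

Step 3
Reactants: 5 4-(benzyloxy)-3-hydroxybenzaldehyde
Product: 6 4-(benzyloxy)-3-(methoxymethoxy)benzaldehyde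
Conditions: MOMCl, K2CO3, acetone, rt
Reagents that add atoms: chloromethyl methyl ether (MOMCl), COCCl
Why: MOM protection of the single free phenol under mild carbonate base; the non-enolisable aldehyde and the benzyl ether are inert.

Step 4
Reactants: 6 4-(benzyloxy)-3-(methoxymethoxy)benzaldehyde
Product: 7 1-(benzyloxy)-4-ethynyl-2-(methoxymethoxy)benzene
Conditions: dimethyl (1-diazo-2-oxopropyl)phosphonate, K2CO3, MeOH, rt
Reagents that add atoms: dimethyl (1-diazo-2-oxopropyl)phosphonate, COP(=O)(OC)C(=[N+]=[N-])C(C)=O
Why: Ohira–Bestmann variant of the Seyferth–Gilbert homologation: methanolysis gives the diazomethylphosphonate anion, which olefinates the aldehyde; loss of N2 and a 1,2-hydrogen shift give the terminal alkyne under conditions that spare MOM and benzyl ethers.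

Step 5
Reactants: 4 2-iodo-1,3,5-tris(methoxymethoxy)benzene; 7 1-(benzyloxy)-4-ethynyl-2-(methoxymethoxy)benzene; 8 carbon monoxide
Product: 9 3-[4-(benzyloxy)-3-(methoxymethoxy)phenyl]-1-[2,4,6-tris(methoxymethoxy)phenyl]prop-2-yn-1-one
Conditions: PdCl2(PPh3)2 (5 mol %), CuI (2 mol %), Et3N, THF, CO (5 bar), 40 °C, slow addition of 7
Reagents that add atoms: carbon monoxide (compound 8), [C-]#[O+]
Why: Zerovalent palladium, formed in situ from PdCl2(PPh3)2, adds oxidatively to the C–I bond of 4; CO then inserts to give the aroylpalladium iodide, which takes the acetylide of 7 from copper and reductively eliminates ynone 9, so C4a–C4 and C4–C3 (flavone numbering) form in one operation. The closest known reaction type is the palladium/copper-catalysed carbonylative Sonogashira coupling of aryl iodides with terminal alkynes to alkynyl ketones. No ring is closed and no stereocentre is formed. The selectivity needed is acylation ahead of direct aryl–alkynyl coupling and of oxidative alkyne dimerisation. It is secured by the substrate, because the electron-rich aryl group flanked by two ortho OMOM groups migrates to CO fast while transmetalation at the crowded arylpalladium centre is slow, and it is reinforced by CO pressure, low CuI loading, slow addition of 7 and exclusion of oxygen. MOM acetals and the benzyl ether are inert to these mildly basic conditions, and the tertiary amine cannot add to the ynone.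

Step 6
Reactants: 9 3-[4-(benzyloxy)-3-(methoxymethoxy)phenyl]-1-[2,4,6-tris(methoxymethoxy)phenyl]prop-2-yn-1-one
Product: 11 4'-O-benzylluteolin (2-[4-(benzyloxy)-3-hydroxyphenyl]-5,7-dihydroxy-4H-chromen-4-one), via tetraol ynone 10 (not isolated)
Conditions: HCl, MeOH–THF, 50 °C; evaporate; then K2CO3, acetone, 50 °C; dilute aq. HCl work-up
Reagents that add atoms: none
Why: Acid-catalysed transacetalisation with methanol cleaves all four MOM ethers, and intramolecular 6-endo-dig oxa-Michael addition of an ortho hydroxyl to the ynone (acid-promoted in part, completed by carbonate in an aprotic solvent, which favours 6-endo over 5-exo closure) forms ring C; the two ortho hydroxyls are equivalent, so only one flavone can result, and any HCl or water adduct of the ynone converges on it by addition–elimination or cyclodehydration.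

Step 7
Reactants: 11 4'-O-benzylluteolin
Product: 12 4'-O-benzylluteolin 7,3'-bis(hydrogen sulfate)
Conditions: SO3·pyridine (6 equiv), DMF, rt to 40 °C; then aq. NaHCO3; Sephadex LH-20
Reagents that add atoms: sulfur trioxide–pyridine complex, O=S(=O)([O-])[n+]1ccccc1
Why: O-sulfation of phenols by a sulfur trioxide–amine complex should take the acidic 7-OH and the free 3'-OH, while 5-OH is deactivated by its hydrogen bond to the C4 carbonyl and 4'-O is blocked as the benzyl ether.

Step 8
Reactants: 12 4'-O-benzylluteolin 7,3'-bis(hydrogen sulfate) (as disodium salt)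
Product: 13 luteolin 7,3'-disulfate
Conditions: H2 (1 atm), 10 % Pd/C, MeOH–H2O, rt
Reagents that add atoms: none
Why: Catalytic hydrogenolysis of the benzyl aryl ether under neutral conditions; aryl sulfate salts and the flavone C2=C3 bond should withstand hydrogen at atmospheric pressure, and the salt form prevents acid-catalysed loss of sulfate.

Compound list
1 | phloroglucinol | Oc1cc(O)cc(O)c1 | starting material
2 | 1,3,5-tris(methoxymethoxy)benzene | COCOc1cc(OCOC)cc(OCOC)c1 | intermediate
3 | [2,4,6-tris(methoxymethoxy)phenyl]lithium | [Li]c1c(OCOC)cc(OCOC)cc1OCOC | intermediate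
4 | 2-iodo-1,3,5-tris(methoxymethoxy)benzene | COCOc1cc(OCOC)c(I)c(OCOC)c1 | intermediate
5 | 4-(benzyloxy)-3-hydroxybenzaldehyde | O=Cc1ccc(OCc2ccccc2)c(O)c1 | starting material
6 | 4-(benzyloxy)-3-(methoxymethoxy)benzaldehyde | O=Cc1ccc(OCc2ccccc2)c(OCOC)c1 | intermediate
7 | 1-(benzyloxy)-4-ethynyl-2-(methoxymethoxy)benzene | C#Cc1ccc(OCc2ccccc2)c(OCOC)c1 | intermediate
8 | carbon monoxide | [C-]#[O+] | starting material
9 | 3-[4-(benzyloxy)-3-(methoxymethoxy)phenyl]-1-[2,4,6-tris(methoxymethoxy)phenyl]prop-2-yn-1-one | COCOc1cc(OCOC)c(C(=O)C#Cc2ccc(OCc3ccccc3)c(OCOC)c2)c(OCOC)c1 | intermediate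
10 | 3-[4-(benzyloxy)-3-hydroxyphenyl]-1-(2,4,6-trihydroxyphenyl)prop-2-yn-1-one | O=C(C#Cc1ccc(OCc2ccccc2)c(O)c1)c1c(O)cc(O)cc1O | intermediate
11 | 2-[4-(benzyloxy)-3-hydroxyphenyl]-5,7-dihydroxy-4H-chromen-4-one (4'-O-benzylluteolin) | O=c1cc(-c2ccc(OCc3ccccc3)c(O)c2)oc2cc(O)cc(O)c12 | intermediate
12 | 2-[4-(benzyloxy)-3-(sulfooxy)phenyl]-5-hydroxy-4-oxo-4H-chromen-7-yl hydrogen sulfate (4'-O-benzylluteolin 7,3'-disulfate) | O=c1cc(-c2ccc(OCc3ccccc3)c(OS(=O)(=O)O)c2)oc2cc(OS(=O)(=O)O)cc(O)c12 | intermediate
13 | luteolin 7,3'-disulfate (5-hydroxy-2-[4-hydroxy-3-(sulfooxy)phenyl]-4-oxo-4H-chromen-7-yl hydrogen sulfate) | O=c1cc(-c2ccc(O)c(OS(=O)(=O)O)c2)oc2cc(OS(=O)(=O)O)cc(O)c12 | target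

Total step count: 8.
Longest linear sequence: 6 steps (steps 1, 2, 5, 6, 7, 8; the branch through steps 3 and 4 is equally long).

Steps most likely to fail

Step 5. Direct aryl–alkynyl coupling may outrun CO insertion, the alkyne may dimerise oxidatively, or oxidative addition at the hindered, electron-rich C–I bond may stall. The fallback sets out from aryllithium 3 (generated from 2 as in step 2) and alkyne 7, and returns to the route at ynone 9. Quenching 3 with DMF should give 2,4,6-tris(methoxymethoxy)benzaldehyde F1. Alkyne 7 is deprotonated with n-BuLi (THF, −78 °C) to its lithium acetylide F2, which adds to F1 to give the racemic propargylic alcohol 3-[4-(benzyloxy)-3-(methoxymethoxy)phenyl]-1-[2,4,6-tris(methoxymethoxy)phenyl]prop-2-yn-1-ol F3. Oxidation with MnO2 (CH2Cl2, rt) removes the carbinol stereocentre and gives 9.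

Step 7. Sulfation may stop short at the 3'-OH next to the benzyloxy group, spill over onto 5-OH, or be undone by hydrolysis during isolation of the polar salt. The fallback sets out from 11 and returns at 12. It installs the sulfates as neutral, chromatographable diesters: 2,2,2-trichloroethyl chlorosulfate, Et3N and DMAP in THF should give 2-[4-(benzyloxy)-3-{[(2,2,2-trichloroethoxy)sulfonyl]oxy}phenyl]-5-hydroxy-4-oxo-4H-chromen-7-yl 2,2,2-trichloroethyl sulfate F4. This is purified on silica and then unmasked by reductive elimination with Zn and HCO2NH4 in MeOH, which leaves the benzyl ether intact and gives 12.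

Step 6. Ring closure may go 5-exo to the aurone, remain incomplete, or be accompanied by decomposition of the polyphenolic ynone under base. The fallback sets out from 9 and returns at 11. It fixes the regiochemistry before deprotection: conjugate addition of Et2NH (EtOH, rt) to the ynone should give the enaminone (E)-3-[4-(benzyloxy)-3-(methoxymethoxy)phenyl]-3-(diethylamino)-1-[2,4,6-tris(methoxymethoxy)phenyl]prop-2-en-1-one F5 (E expected; the geometry is lost on cyclisation). Treatment with HCl in MeOH (60 °C) then cleaves the MOM ethers, and the freed ortho hydroxyl displaces diethylamine at the amine-bearing carbon by addition–elimination, which can only give the six-membered ring of 11.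

Further compounds
F1 | step 5 | 2,4,6-tris(methoxymethoxy)benzaldehyde | COCOc1cc(OCOC)c(C=O)c(OCOC)c1
F2 | step 5 | lithium acetylide of 7, {[4-(benzyloxy)-3-(methoxymethoxy)phenyl]ethynyl}lithium | [Li]C#Cc1ccc(OCc2ccccc2)c(OCOC)c1
F3 | step 5 | 3-[4-(benzyloxy)-3-(methoxymethoxy)phenyl]-1-[2,4,6-tris(methoxymethoxy)phenyl]prop-2-yn-1-ol (racemic) | COCOc1cc(OCOC)c(C(O)C#Cc2ccc(OCc3ccccc3)c(OCOC)c2)c(OCOC)c1
F4 | step 7 | 2-[4-(benzyloxy)-3-{[(2,2,2-trichloroethoxy)sulfonyl]oxy}phenyl]-5-hydroxy-4-oxo-4H-chromen-7-yl 2,2,2-trichloroethyl sulfate | O=c1cc(-c2ccc(OCc3ccccc3)c(OS(=O)(=O)OCC(Cl)(Cl)Cl)c2)oc2cc(OS(=O)(=O)OCC(Cl)(Cl)Cl)cc(O)c12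
F5 | step 6 | (E)-3-[4-(benzyloxy)-3-(methoxymethoxy)phenyl]-3-(diethylamino)-1-[2,4,6-tris(methoxymethoxy)phenyl]prop-2-en-1-one | CCN(CC)/C(c1ccc(OCc2ccccc2)c(OCOC)c1)=C/C(=O)c1c(OCOC)cc(OCOC)cc1OCOC
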